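**Retrosynthetic overview**

- Presumed biosynthesis: farnesyl C1→C10 closure gives a 6-oxygenated germacra-1(10),4-diene; a transannular C2–C8 bond then gives the trans-fused hydroazulene; C4 hydration, 1(10)-epoxidation and C6 acylation finish it.
- Last steps: hydroxyl-directed 1(10)-epoxidation and release of the phenol; the C1=C10 olefin closes the five-membered ring (formed second) by carbonyl coupling of a C1 aldehyde with a C10 methyl ketone.
- Key step: the C2–C8 bond closes the seven-membered ring (formed first): C2, as the enamine of the C1 aldehyde, adds to C8 of a C8=C9–C10(=O) enone and sets both ring-fusion centres.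
- The C6–C7 bond (the farnesyl C1–C10 bond) comes from a syn-selective (Z)-allylboration; the C4 carbinol comes from (R)-linalool.
- Purchased materials: (R)-linalool, (Z)-4-methylpent-2-ene, methyl vinyl ketone, 4-(benzyloxy)benzoyl chloride.

Assumption: positions are given in germacrane numbering (C7 isopropyl, C6 ester oxygen, C4 carbinol, C1/C10 epoxide, C2 and C8 ring fusion), and the biosynthesis in the first line is presumed, not established.

**Route**

Step 1
Reactants: 1 (R)-linalool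
Product: 2 triethyl{[(3R)-3,7-dimethylocta-1,6-dien-3-yl]oxy}silane
Conditions: TESOTf, 2,6-lutidine, CH2Cl2, −78 to 0 °C
Reagents that add atoms: triethylsilyl trifluoromethanesulfonate, CC[Si](CC)(CC)OS(=O)(=O)C(F)(F)F
Why: Silyl triflate silylation of the hindered tertiary alcohol masks the C4 hydroxyl, so the later γ-hydroxy aldehyde cannot close to a lactol; the stereocentre is not touched.

Step 2
Reactants: 2 triethyl{[(3R)-3,7-dimethylocta-1,6-dien-3-yl]oxy}silane
Product: 4 (3R)-3,7-dimethyl-3-(triethylsilyloxy)oct-6-en-1-ol, via organoborane 3 (not isolated)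
Conditions: 9-BBN, THF, 0 °C to rt; then NaOH, H2O2, 0 °C to rt
Reagents that add atoms: 9-BBN, B1C2CCCC1CCC2 (boron, in 3 only); hydrogen peroxide, OO
Why: Anti-Markovnikov hydroboration–oxidation; the bulky borane adds only to the monosubstituted vinyl group and leaves the trisubstituted olefin alone.

Step 3
Reactants: 4 (3R)-3,7-dimethyl-3-(triethylsilyloxy)oct-6-en-1-ol
Product: 5 (3R)-3,7-dimethyl-3-(triethylsilyloxy)oct-6-enal
Conditions: Dess–Martin periodinane, NaHCO3, CH2Cl2, 0 °C to rt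
Reagents that add atoms: none
Why: Buffered Dess–Martin oxidation of the primary alcohol gives the β-silyloxy aldehyde without β-elimination.

Step 4
Reactants: 5 (3R)-3,7-dimethyl-3-(triethylsilyloxy)oct-6-enal, 6 (Z)-4-methylpent-2-ene
Product: 11 (3S,4S,6R)-6,10-dimethyl-3-(propan-2-yl)-6-(triethylsilyloxy)undeca-1,9-dien-4-ol, via allylpotassium 7 (not isolated), via borate 8 (not isolated), via allylborane 9 (not isolated), via borinate 10 (not isolated)
Conditions: 6, n-BuLi, KOtBu, THF, −78 to −45 °C; (+)-Ipc2BOMe (from (−)-α-pinene), −78 °C; BF3·OEt2; 5, −78 °C; then NaOH, H2O2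
Reagents that add atoms: potassium tert-butoxide, CC(C)(C)[O-].[K+] (potassium, in 7 and 8 only); (+)-B-methoxydiisopinocampheylborane, COB([C@H]1C[C@H]2C[C@H](C2(C)C)[C@@H]1C)[C@H]1C[C@H]2C[C@H](C2(C)C)[C@@H]1C (boron and isopinocampheyl groups, in 8 to 10 only)
Why: Brown asymmetric allylboration of the crotylboration type forms the C6–C7 bond: the chair transition state turns the (Z)-allylborane into the syn C6-oxygen/C7-isopropyl relationship, and the (+)-isopinocampheyl ligands direct attack to the Re face of the aldehyde, giving (4S) and (3S) under reagent control.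

Step 5
Reactants: 11 (3S,4S,6R)-6,10-dimethyl-3-(propan-2-yl)-6-(triethylsilyloxy)undeca-1,9-dien-4-ol, 12 4-(benzyloxy)benzoyl chloride
Product: 13 (3S,4S,6R)-6,10-dimethyl-3-(propan-2-yl)-6-(triethylsilyloxy)undeca-1,9-dien-4-yl 4-(benzyloxy)benzoate
Conditions: pyridine, DMAP (cat.), CH2Cl2, 0 °C to rt
Reagents that add atoms: none
Why: DMAP-catalysed acylation of the only free hydroxyl installs the natural ester in protected form; no stereocentre is touched.

Step 6
Reactants: 13 (3S,4S,6R)-6,10-dimethyl-3-(propan-2-yl)-6-(triethylsilyloxy)undeca-1,9-dien-4-yl 4-(benzyloxy)benzoate, 14 methyl vinyl ketone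
Product: 15 (3E,5S,6S,8R)-8,12-dimethyl-2-oxo-5-(propan-2-yl)-8-(triethylsilyloxy)trideca-3,11-dien-6-yl 4-(benzyloxy)benzoate
Conditions: 14 (5 equiv), RuCl2(H2IMes)(=CH-C6H4-2-OiPr) (second-generation Hoveyda–Grubbs catalyst, 5 mol %), CH2Cl2, 40 °C
Reagents that add atoms: none
Why: Olefin cross-metathesis of the terminal vinyl group with the enone partner gives the (E)-enone (C8=C9–C10=O); the trisubstituted olefin is a spectator.

Step 7
Reactants: 15 (3E,5S,6S,8R)-8,12-dimethyl-2-oxo-5-(propan-2-yl)-8-(triethylsilyloxy)trideca-3,11-dien-6-yl 4-(benzyloxy)benzoate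
Product: 17 (3E,5S,6S,8R)-8-methyl-2,11-dioxo-5-(propan-2-yl)-8-(triethylsilyloxy)undec-3-en-6-yl 4-(benzyloxy)benzoate, via ozonide 16 (not isolated)
Conditions: O3 (to consumption of the trisubstituted olefin), CH2Cl2, −78 °C; then PPh3, −78 °C to rt
Reagents that add atoms: ozone, [O-][O+]=O
Why: Chemoselective ozonolysis: the electron-rich trisubstituted olefin reacts far faster than the electron-poor enone or the arene, and reductive work-up frees the C1 aldehyde.

Step 8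
Reactants: 17 (3E,5S,6S,8R)-8-methyl-2,11-dioxo-5-(propan-2-yl)-8-(triethylsilyloxy)undec-3-en-6-yl 4-(benzyloxy)benzoate
Product: 18 (1S,2S,3S,4S,6R)-4-formyl-6-methyl-3-(2-oxopropyl)-2-(propan-2-yl)-6-(triethylsilyloxy)cycloheptyl 4-(benzyloxy)benzoate
Conditions: (R)-α,α-diphenylprolinol trimethylsilyl ether (20 mol %), PhCO2H (20 mol %), toluene (0.01 M), rt to 40 °C
Reagents that add atoms: none
Why: Proposed new method: the amine condenses with the C1 aldehyde and the enamine carbon C2 adds to C8 of the tethered (E)-enone in a 7-exo-trig closure that makes the biosynthetic C2–C8 bond; the catalyst shields one enamine face to give (S) at C2, the C7 isopropyl, C8 acetonyl and C2 formyl groups end all-trans (all pseudo-equatorial, and C2 can still equilibrate through the enamine), and the bulky catalyst does not form the ketone enamine that would lead to aldol condensation; closest known reaction type: the amine-catalysed intramolecular Michael addition of aldehydes to enones, established for five- and six-membered rings.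

Step 9
Reactants: 18 (1S,2S,3S,4S,6R)-4-formyl-6-methyl-3-(2-oxopropyl)-2-(propan-2-yl)-6-(triethylsilyloxy)cycloheptyl 4-(benzyloxy)benzoate
Product: 20 (3aS,5R,7S,8S,8aR)-2,5-dimethyl-8-(propan-2-yl)-5-(triethylsilyloxy)-1,3a,4,5,6,7,8,8a-octahydroazulen-7-yl 4-(benzyloxy)benzoate, via titanium pinacolate 19 (not isolated)
Conditions: TiCl3(DME)1.5, Zn(Cu), DME, reflux, slow addition of 18
Reagents that add atoms: titanium trichloride (as its DME complex), Cl[Ti](Cl)Cl (titanium, in 19 only)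
Why: McMurry coupling of the 1,5-keto aldehyde by low-valent titanium forms the C1=C10 olefin and closes the cyclopentene; the two coupling arms are trans-diequatorial, so the ring fusion stays trans, and the fast five-ring aldehyde–ketone coupling outruns attack on the aryl ester.

Step 10
Reactants: 20 (3aS,5R,7S,8S,8aR)-2,5-dimethyl-8-(propan-2-yl)-5-(triethylsilyloxy)-1,3a,4,5,6,7,8,8a-octahydroazulen-7-yl 4-(benzyloxy)benzoate
Product: 21 (3aS,5R,7S,8S,8aR)-5-hydroxy-2,5-dimethyl-8-(propan-2-yl)-1,3a,4,5,6,7,8,8a-octahydroazulen-7-yl 4-(benzyloxy)benzoate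
Conditions: HF·pyridine, pyridine, THF, 0 °C to rt
Reagents that add atoms: none
Why: Fluoride cleavage of the silyl ether frees the tertiary C4 hydroxyl; ester, benzyl ether and olefin are inert.

Step 11
Reactants: 21 (3aS,5R,7S,8S,8aR)-5-hydroxy-2,5-dimethyl-8-(propan-2-yl)-1,3a,4,5,6,7,8,8a-octahydroazulen-7-yl 4-(benzyloxy)benzoate
Product: 22 (2R,3S,3aS,5R,7S,8S,8aR)-2,3-epoxy-5-hydroxy-2,5-dimethyl-8-(propan-2-yl)decahydroazulen-7-yl 4-(benzyloxy)benzoate
Conditions: VO(acac)2 (5 mol %), t-BuOOH, CH2Cl2, 0 °C to rt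
Reagents that add atoms: tert-butyl hydroperoxide, CC(C)(C)OO
Why: Hydroxyl-directed vanadium-catalysed epoxidation: the β-oriented C4 hydroxyl (bishomoallylic) binds the vanadium peroxide and delivers oxygen to the β face of the C1=C10 olefin, giving the β-epoxide; the cis hydroxyl cannot open the epoxide from the rear.

Step 12
Reactants: 22 (2R,3S,3aS,5R,7S,8S,8aR)-2,3-epoxy-5-hydroxy-2,5-dimethyl-8-(propan-2-yl)decahydroazulen-7-yl 4-(benzyloxy)benzoate
Product: 23 (2R,3S,3aS,5R,7S,8S,8aR)-2,3-epoxy-5-hydroxy-2,5-dimethyl-8-(propan-2-yl)decahydroazulen-7-yl 4-hydroxybenzoate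
Conditions: H2 (1 atm), Pd/C, EtOAc, rt
Reagents that add atoms: none
Why: Hydrogenolysis of the aryl benzyl ether frees the phenol; the trialkyl epoxide, the ester and the tertiary alcohol are not benzylic and survive.

**Compound list**

1 | (R)-linalool, (3R)-3,7-dimethylocta-1,6-dien-3-ol | C=C[C@](C)(O)CCC=C(C)C | starting material
2 | triethyl{[(3R)-3,7-dimethylocta-1,6-dien-3-yl]oxy}silane | C=C[C@](C)(O[Si](CC)(CC)CC)CCC=C(C)C | intermediate
3 | 9-[(3S)-3,7-dimethyl-3-(triethylsilyloxy)oct-6-en-1-yl]-9-borabicyclo[3.3.1]nonane (same spatial arrangement as 2) | CC(C)=CCC[C@@](C)(O[Si](CC)(CC)CC)CCB1C2CCCC1CCC2 | intermediate (not isolated)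
4 | (3R)-3,7-dimethyl-3-(triethylsilyloxy)oct-6-en-1-ol | OCC[C@](C)(O[Si](CC)(CC)CC)CCC=C(C)C | intermediate
5 | (3R)-3,7-dimethyl-3-(triethylsilyloxy)oct-6-enal | O=CC[C@](C)(O[Si](CC)(CC)CC)CCC=C(C)C | intermediate
6 | (Z)-4-methylpent-2-ene | C/C=C\C(C)C | starting material
7 | (Z)-(4-methylpent-2-en-1-yl)potassium | [K+].[CH2-]/C=C\C(C)C | intermediate (not isolated)
8 | potassium methoxy[(2Z)-4-methylpent-2-en-1-yl]bis(isopinocampheyl)borate | [K+].CO[B-](C/C=C\C(C)C)([C@H]1C[C@H]2C[C@H](C2(C)C)[C@@H]1C)[C@H]1C[C@H]2C[C@H](C2(C)C)[C@@H]1C | intermediate (not isolated)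
9 | [(2Z)-4-methylpent-2-en-1-yl]bis(isopinocampheyl)borane | C(/C=C\C(C)C)B([C@H]1C[C@H]2C[C@H](C2(C)C)[C@@H]1C)[C@H]1C[C@H]2C[C@H](C2(C)C)[C@@H]1C | intermediate (not isolated)
10 | (3S,4S,6R)-6,10-dimethyl-3-(propan-2-yl)-6-(triethylsilyloxy)undeca-1,9-dien-4-yl bis(isopinocampheyl)borinate | C=C[C@H](C(C)C)[C@@H](OB([C@H]1C[C@H]2C[C@H](C2(C)C)[C@@H]1C)[C@H]1C[C@H]2C[C@H](C2(C)C)[C@@H]1C)C[C@](C)(O[Si](CC)(CC)CC)CCC=C(C)C | intermediate (not isolated)
11 | (3S,4S,6R)-6,10-dimethyl-3-(propan-2-yl)-6-(triethylsilyloxy)undeca-1,9-dien-4-ol | C=C[C@H](C(C)C)[C@@H](O)C[C@](C)(O[Si](CC)(CC)CC)CCC=C(C)C | intermediate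
12 | 4-(benzyloxy)benzoyl chloride | O=C(Cl)c1ccc(OCc2ccccc2)cc1 | starting material
13 | (3S,4S,6R)-6,10-dimethyl-3-(propan-2-yl)-6-(triethylsilyloxy)undeca-1,9-dien-4-yl 4-(benzyloxy)benzoate | C=C[C@H](C(C)C)[C@@H](OC(=O)c1ccc(OCc2ccccc2)cc1)C[C@](C)(O[Si](CC)(CC)CC)CCC=C(C)C | intermediate
14 | methyl vinyl ketone (but-3-en-2-one) | CC(=O)C=C | starting material
15 | (3E,5S,6S,8R)-8,12-dimethyl-2-oxo-5-(propan-2-yl)-8-(triethylsilyloxy)trideca-3,11-dien-6-yl 4-(benzyloxy)benzoate | CC(=O)/C=C/[C@H](C(C)C)[C@@H](OC(=O)c1ccc(OCc2ccccc2)cc1)C[C@](C)(O[Si](CC)(CC)CC)CCC=C(C)C | intermediate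
16 | (3E,5S,6S,8R)-10-(5,5-dimethyl-1,2,4-trioxolan-3-yl)-8-methyl-2-oxo-5-(propan-2-yl)-8-(triethylsilyloxy)dec-3-en-6-yl 4-(benzyloxy)benzoate (ozonide, epimers at the trioxolane carbon) | CC(=O)/C=C/[C@H](C(C)C)[C@@H](OC(=O)c1ccc(OCc2ccccc2)cc1)C[C@](C)(O[Si](CC)(CC)CC)CCC1OOC(C)(C)O1 | intermediate (not isolated)
17 | (3E,5S,6S,8R)-8-methyl-2,11-dioxo-5-(propan-2-yl)-8-(triethylsilyloxy)undec-3-en-6-yl 4-(benzyloxy)benzoate | CC(=O)/C=C/[C@H](C(C)C)[C@@H](OC(=O)c1ccc(OCc2ccccc2)cc1)C[C@](C)(O[Si](CC)(CC)CC)CCC=O | intermediate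
18 | (1S,2S,3S,4S,6R)-4-formyl-6-methyl-3-(2-oxopropyl)-2-(propan-2-yl)-6-(triethylsilyloxy)cycloheptyl 4-(benzyloxy)benzoate | CC(=O)C[C@H]1[C@H](C(C)C)[C@@H](OC(=O)c2ccc(OCc3ccccc3)cc2)C[C@](C)(O[Si](CC)(CC)CC)C[C@@H]1C=O | intermediate
19 | titanium pinacolate of 18 (cyclic titanium 2,3-diolate of the bicyclic skeleton, other ligands on titanium omitted, diol carbons unassigned) | CC(C)[C@H]1[C@@H]2CC3(C)O[Ti]OC3[C@H]2C[C@@](C)(O[Si](CC)(CC)CC)C[C@@H]1OC(=O)c1ccc(OCc2ccccc2)cc1 | intermediate (not isolated)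
20 | (3aS,5R,7S,8S,8aR)-2,5-dimethyl-8-(propan-2-yl)-5-(triethylsilyloxy)-1,3a,4,5,6,7,8,8a-octahydroazulen-7-yl 4-(benzyloxy)benzoate | CC(C)[C@H]1[C@@H]2CC(C)=C[C@H]2C[C@@](C)(O[Si](CC)(CC)CC)C[C@@H]1OC(=O)c1ccc(OCc2ccccc2)cc1 | intermediate
21 | (3aS,5R,7S,8S,8aR)-5-hydroxy-2,5-dimethyl-8-(propan-2-yl)-1,3a,4,5,6,7,8,8a-octahydroazulen-7-yl 4-(benzyloxy)benzoate | CC(C)[C@H]1[C@@H]2CC(C)=C[C@H]2C[C@@](C)(O)C[C@@H]1OC(=O)c1ccc(OCc2ccccc2)cc1 | intermediate
22 | (2R,3S,3aS,5R,7S,8S,8aR)-2,3-epoxy-5-hydroxy-2,5-dimethyl-8-(propan-2-yl)decahydroazulen-7-yl 4-(benzyloxy)benzoate (trans ring fusion, β-epoxide) | CC(C)[C@H]1[C@@H]2C[C@@]3(C)O[C@H]3[C@H]2C[C@@](C)(O)C[C@@H]1OC(=O)c1ccc(OCc2ccccc2)cc1 | intermediate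
23 | (2R,3S,3aS,5R,7S,8S,8aR)-2,3-epoxy-5-hydroxy-2,5-dimethyl-8-(propan-2-yl)decahydroazulen-7-yl 4-hydroxybenzoate (CNP0245441.1) | CC(C)[C@H]1[C@@H]2C[C@@]3(C)O[C@H]3[C@H]2C[C@@](C)(O)C[C@@H]1OC(=O)c1ccc(O)cc1 | target

**Totals and risks**

Total step count: 12. Longest linear sequence: 12 steps (1 to 23); 6, 12 and 14 are purchased.

Steps most likely to fail:

1. Step 8. The seven-membered enamine Michael closure is slower than the known five- and six-ring cases, and the enone could lose the C6 ester by vinylogous elimination. Fallback: pre-form the nucleophile and close under Lewis acid instead of amine catalysis. It sets out from 13. Ozonolysis of the trisubstituted olefin only (O3, CH2Cl2, −78 °C; PPh3) gives (3S,4S,6R)-6-methyl-9-oxo-3-(propan-2-yl)-6-(triethylsilyloxy)non-1-en-4-yl 4-(benzyloxy)benzoate F1. TBSOTf and Et3N give the silyl enol ether (3S,4S,6R)-9-[(tert-butyldimethylsilyl)oxy]-6-methyl-3-(propan-2-yl)-6-(triethylsilyloxy)nona-1,8-dien-4-yl 4-(benzyloxy)benzoate F2. Cross-metathesis with 14 (same ruthenium catalyst as step 6; the internal silyl enol ether is a poor metathesis partner) gives (3E,5S,6S,8R)-11-[(tert-butyldimethylsilyl)oxy]-8-methyl-2-oxo-5-(propan-2-yl)-8-(triethylsilyloxy)undeca-3,10-dien-6-yl 4-(benzyloxy)benzoate F3. BF3·OEt2 in CH2Cl2 at −78 °C (intramolecular Mukaiyama–Michael addition) and aqueous work-up bring the route back at 18.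

2. Step 9. Low-valent titanium may attack the aryl ester, or stop at the pinacol. Fallback: olefin metathesis in place of carbonyl coupling. It sets out from 18. Non-basic methylenation of both carbonyl groups (Zn, CH2Br2, TiCl4, THF) gives (1S,2S,3R,4R,6R)-4-ethenyl-6-methyl-3-(2-methylprop-2-en-1-yl)-2-(propan-2-yl)-6-(triethylsilyloxy)cycloheptyl 4-(benzyloxy)benzoate F4. Ring-closing metathesis with RuCl2(H2IMes)(PCy3)(=CHPh) (second-generation Grubbs catalyst, CH2Cl2, 40 °C) closes the methylcyclopentene and comes back at 20.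

3. Step 11. The C4 hydroxyl may not reach the olefin, and the face selectivity would then be lost. Fallback: a halohydrin route in place of directed oxygen transfer. It sets out from 21. NBS in THF/H2O at 0 °C puts the bromonium ion on the open α face, and water opens it at the tertiary carbon from the β face to give (2R,3R,3aS,5R,7S,8S,8aS)-3-bromo-2,5-dihydroxy-2,5-dimethyl-8-(propan-2-yl)decahydroazulen-7-yl 4-(benzyloxy)benzoate F5. DBU in CH2Cl2 closes the β-epoxide with inversion at C1 and comes back at 22.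

**Further compounds**

F1 | step 8 | (3S,4S,6R)-6-methyl-9-oxo-3-(propan-2-yl)-6-(triethylsilyloxy)non-1-en-4-yl 4-(benzyloxy)benzoate | C=C[C@H](C(C)C)[C@@H](OC(=O)c1ccc(OCc2ccccc2)cc1)C[C@](C)(O[Si](CC)(CC)CC)CCC=O
F2 | step 8 | (3S,4S,6R)-9-[(tert-butyldimethylsilyl)oxy]-6-methyl-3-(propan-2-yl)-6-(triethylsilyloxy)nona-1,8-dien-4-yl 4-(benzyloxy)benzoate (enol ether E/Z mixture) | C=C[C@H](C(C)C)[C@@H](OC(=O)c1ccc(OCc2ccccc2)cc1)C[C@](C)(O[Si](CC)(CC)CC)CC=CO[Si](C)(C)C(C)(C)C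
F3 | step 8 | (3E,5S,6S,8R)-11-[(tert-butyldimethylsilyl)oxy]-8-methyl-2-oxo-5-(propan-2-yl)-8-(triethylsilyloxy)undeca-3,10-dien-6-yl 4-(benzyloxy)benzoate (enol ether E/Z mixture) | CC(=O)/C=C/[C@H](C(C)C)[C@@H](OC(=O)c1ccc(OCc2ccccc2)cc1)C[C@](C)(O[Si](CC)(CC)CC)CC=CO[Si](C)(C)C(C)(C)C
F4 | step 9 | (1S,2S,3R,4R,6R)-4-ethenyl-6-methyl-3-(2-methylprop-2-en-1-yl)-2-(propan-2-yl)-6-(triethylsilyloxy)cycloheptyl 4-(benzyloxy)benzoate | C=C(C)C[C@H]1[C@H](C(C)C)[C@@H](OC(=O)c2ccc(OCc3ccccc3)cc2)C[C@](C)(O[Si](CC)(CC)CC)C[C@@H]1C=C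
F5 | step 11 | (2R,3R,3aS,5R,7S,8S,8aS)-3-bromo-2,5-dihydroxy-2,5-dimethyl-8-(propan-2-yl)decahydroazulen-7-yl 4-(benzyloxy)benzoate | CC(C)[C@H]1[C@@H]2C[C@@](C)(O)[C@H](Br)[C@H]2C[C@@](C)(O)C[C@@H]1OC(=O)c1ccc(OCc2ccccc2)cc1
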